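**Retrosynthetic overview**

1. Feature: the cyclohexene C1–C14–C13–C12=C11–C15 holds its double bond at bridgehead C11 of the bicyclo[9.3.1] core (12-membered ring C1 to C11, closed through C15), and C12 is also the α-carbon of the γ-lactam. This is the retron of a [4+2] whose diene C13=C12–C11=C15 carries the tether on its 2-position, C11.
2. Key disconnection: C13–C14 and C1–C15, an intramolecular Diels–Alder reaction of a 3-methylene-4-isopropylidene-γ-lactam with a C2-oxo vinyl ketone. The C2 ketone is removed afterwards by Luche reduction and Barton–McCombie deoxygenation.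
3. Tether: C5–C6 by BINOL–titanium allylation of a C6 enal with an allylstannane made from acrolein and a 2-(chloromethyl)allylsilane. The C2 carbinol is oxidised to the vinyl ketone last.
4. Diene lactam: isopropyl ketone, then tetrasubstituted enol triflate, then Stille coupling with an α-stannylacrylate, then N-deprotection and lactamisation.
5. C10 and the E-C7=C8 alkene: chelate-enolate Claisen rearrangement of a Boc-glycine ester of a glyceraldehyde-derived allylic alcohol. Ring order: γ-lactam first (step 11), then cyclohexene and 12-membered ring together (step 20).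

Key step: step 20

Remark: atom labels are those of the target skeleton (C1 ring CH next to C15 Me2; C2–C3 chain; C4 exo-methylene carbon; C6 acetoxy carbon; C7=C8; C10 N-bearing carbon; C11=C12 ring alkene; C13, C14 ring CH2; C18 lactam C=O). The target is (1R,6S,7E,10R) in these labels. Stannane 23 is used as the racemate, so 24–26 are pairs of C2 epimers that converge in ketone 27.

**Route**

Step 1
Reactants: 1 (R)-2,2-dimethyl-1,3-dioxolane-4-carbaldehyde [(R)-glyceraldehyde acetonide]
Product: 2 1-[(4R)-2,2-dimethyl-1,3-dioxolan-4-yl]-2-methylprop-2-en-1-ol (both carbinol epimers)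
Conditions: isopropenylMgBr, THF, −78 °C; aq. NH4Cl
Reagents that add atoms: isopropenylmagnesium bromide, C=C(C)[Mg]Br
Why: Grignard 1,2-addition to the aldehyde gives the allylic alcohol, and the carbinol centre may form unselectively because step 2 oxidises it.

Step 2
Reactants: 2 1-[(4R)-2,2-dimethyl-1,3-dioxolan-4-yl]-2-methylprop-2-en-1-ol
Product: 3 1-[(4R)-2,2-dimethyl-1,3-dioxolan-4-yl]-2-methylprop-2-en-1-one
Conditions: Dess–Martin periodinane, NaHCO3, CH2Cl2, 0 °C → rt
Reagents that add atoms: none
Why: Dess–Martin oxidation of the allylic alcohol under buffered, non-enolising conditions should give the α-alkoxy enone without loss of the dioxolane stereocentre.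

Step 3
Reactants: 3 1-[(4R)-2,2-dimethyl-1,3-dioxolan-4-yl]-2-methylprop-2-en-1-one
Product: 4 (1S)-1-[(4R)-2,2-dimethyl-1,3-dioxolan-4-yl]-2-methylprop-2-en-1-ol (anti)
Conditions: Zn(BH4)2, Et2O, −78 → −30 °C; aq. NH4Cl
Reagents that add atoms: none
Why: Chelation-controlled (Cram-chelate) 1,2-reduction, in which zinc bridges the ketone and the α-dioxolane oxygen and hydride enters from the side of the C6 hydrogen, should give the anti (S) carbinol at C7.

Step 4
Reactants: 4 (1S)-1-[(4R)-2,2-dimethyl-1,3-dioxolan-4-yl]-2-methylprop-2-en-1-ol; 5 N-Boc-glycine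
Product: 6 (1S)-1-[(4R)-2,2-dimethyl-1,3-dioxolan-4-yl]-2-methylprop-2-en-1-yl N-(tert-butoxycarbonyl)glycinate
Conditions: DCC, DMAP (cat.), CH2Cl2, 0 °C → rt
Reagents that add atoms: none
Why: Steglich esterification acylates the secondary allylic alcohol without touching its configuration.

Step 5
Reactants: 6 (1S)-1-[(4R)-2,2-dimethyl-1,3-dioxolan-4-yl]-2-methylprop-2-en-1-yl N-(tert-butoxycarbonyl)glycinate
Product: 8 (2R,4E)-2-[(tert-butoxycarbonyl)amino]-5-[(4S)-2,2-dimethyl-1,3-dioxolan-4-yl]-4-methylpent-4-enoic acid, via zinc-chelated ester enolate 7 (not isolated)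
Conditions: LDA (2.7 equiv), ZnCl2 (1.2 equiv), THF, −78 °C → rt; cold 1 M HCl
Reagents that add atoms: none
Why: In the chelate-enolate Claisen rearrangement the N,O-chelated enolate (geometry fixed) reacts through a chair with the dioxolanyl group equatorial, which should give the E-trisubstituted C7=C8 alkene and transfer the (S) configuration of C7 to (R) at C10.

Step 6
Reactants: 8 (2R,4E)-2-[(tert-butoxycarbonyl)amino]-5-[(4S)-2,2-dimethyl-1,3-dioxolan-4-yl]-4-methylpent-4-enoic acid
Product: 9 tert-butyl N-[(2R,4E)-5-[(4S)-2,2-dimethyl-1,3-dioxolan-4-yl]-1-[methoxy(methyl)amino]-4-methyl-1-oxopent-4-en-2-yl]carbamate (Weinreb amide)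
Conditions: MeNHOMe·HCl, EDC·HCl, HOBt, N-methylmorpholine, CH2Cl2, 0 °C → rt
Reagents that add atoms: N,O-dimethylhydroxylamine hydrochloride, CNOC.Cl
Why: Carbodiimide/HOBt amide coupling of a urethane-protected amino acid gives the Weinreb amide without epimerising C10.

Step 7
Reactants: 9 Weinreb amide
Product: 10 tert-butyl N-[(4R,6E)-7-[(4S)-2,2-dimethyl-1,3-dioxolan-4-yl]-2,6-dimethyl-3-oxohept-6-en-4-yl]carbamate (isopropyl ketone)
Conditions: i-PrMgCl (3.5 equiv), THF, −15 → 0 °C; aq. NH4Cl
Reagents that add atoms: isopropylmagnesium chloride, CC(C)[Mg]Cl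
Why: Weinreb ketone synthesis, in which the first equivalent deprotonates the carbamate (shielding C10 as its N-anion) and the chelated tetrahedral adduct prevents over-addition.

Step 8
Reactants: 10 isopropyl ketone
Product: 12 (4R,6E)-4-[(tert-butoxycarbonyl)amino]-7-[(4S)-2,2-dimethyl-1,3-dioxolan-4-yl]-2,6-dimethylhepta-2,6-dien-3-yl trifluoromethanesulfonate, via dipotassium enolate 11 (not isolated)
Conditions: KHMDS (2.2 equiv), THF, −78 °C; PhNTf2, −78 → 0 °C
Reagents that add atoms: N-phenylbis(trifluoromethanesulfonimide), O=S(=O)(N(c1ccccc1)S(=O)(=O)C(F)(F)F)C(F)(F)F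
Why: Kinetic enolisation and O-triflation, in which the carbamate N-anion disfavours removal of the C10 proton so the second equivalent of base takes the isopropyl methine proton, should give the tetrasubstituted C11=C15 enol triflate with C10 intact.

Step 9
Reactants: 13 methyl propiolate
Product: 14 methyl 2-(tributylstannyl)prop-2-enoate
Conditions: Bu3SnH, Pd(PPh3)4 (2 mol%), THF, 0 °C → rt
Reagents that add atoms: tributyltin hydride, CCCC[SnH](CCCC)CCCC
Why: Palladium-catalysed syn-hydrostannation of an alkynoate places tin on the carbon α to the ester.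

Step 10
Reactants: 12 enol triflate; 14 methyl 2-(tributylstannyl)prop-2-enoate
Product: 15 methyl (4R,6E)-4-[(tert-butoxycarbonyl)amino]-7-[(4S)-2,2-dimethyl-1,3-dioxolan-4-yl]-6-methyl-2-methylidene-3-(propan-2-ylidene)hept-6-enoate
Conditions: Pd(PPh3)4 (10 mol%), CuCl, LiCl, DMSO, 60 °C
Reagents that add atoms: none
Why: Stille coupling under copper(I) chloride/lithium chloride acceleration, the variant suited to hindered vinyl triflates and 1-substituted vinylstannanes, forms the C11–C12 bond of the cross-conjugated diene ester.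

Step 11
Reactants: 15 diene ester
Product: 17 (5R)-5-[(2E,4S)-4,5-dihydroxy-2-methylpent-2-en-1-yl]-3-methylidene-4-(propan-2-ylidene)pyrrolidin-2-one, via ammonium trifluoroacetate 16 (not isolated)
Conditions: TFA–H2O (9:1), CH2Cl2, 0 °C; evaporate; Et3N, MeOH (0.02 M), rt
Reagents that add atoms: none
Why: Acidolysis removes the Boc group and the acetonide together, and on neutralisation the free C10 amine closes the γ-lactam on the methyl ester by 5-exo-trig acyl substitution, which locks the diene s-cis.

Step 12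
Reactants: 17 lactam diol
Product: 18 (2E)-3-methyl-4-[(2R)-4-methylidene-5-oxo-3-(propan-2-ylidene)pyrrolidin-2-yl]but-2-enal
Conditions: NaIO4, THF–H2O, 0 °C
Reagents that add atoms: none
Why: Periodate (Malaprade) cleavage of the terminal 1,2-diol removes C5 as formaldehyde and leaves C6 as the E-enal under neutral conditions.

Step 13
Reactants: 19 acrolein; 20 [2-(chloromethyl)prop-2-en-1-yl]trimethylsilane
Product: 21 5-(chloromethyl)hexa-1,5-dien-3-ol (racemic)
Conditions: TiCl4, CH2Cl2, −78 °C
Reagents that add atoms: none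
Why: Hosomi–Sakurai allylation adds the allylsilane 1,2 to the enal, forming C2–C3 and keeping the allylic chloride; C2 may be racemic because it is oxidised later.

Step 14
Reactants: 21 5-(chloromethyl)hexa-1,5-dien-3-ol
Product: 22 tert-butyl{[5-(chloromethyl)hexa-1,5-dien-3-yl]oxy}dimethylsilane
Conditions: TBSCl, imidazole, DMF, rt
Reagents that add atoms: tert-butyldimethylsilyl chloride, CC(C)(C)[Si](C)(C)Cl
Why: Silylation of the secondary alcohol masks C2–OH through the stannylation and the allylation.

Step 15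
Reactants: 22 silyl ether chloride
Product: 23 tributyl(2-{2-[(tert-butyldimethylsilyl)oxy]but-3-en-1-yl}prop-2-en-1-yl)stannane
Conditions: Bu3SnLi (from Bu3SnH, LDA), THF, −78 → 0 °C
Reagents that add atoms: tributyltin hydride, CCCC[SnH](CCCC)CCCC
Why: Nucleophilic displacement of the allylic chloride by the stannyl anion gives the 2-substituted allylstannane (SN2 and SN2′ lead to the same product).

Step 16
Reactants: 18 lactam enal; 23 allylstannane
Product: 24 (5R)-5-[(2E,4S)-8-[(tert-butyldimethylsilyl)oxy]-4-hydroxy-2-methyl-6-methylidenedeca-2,9-dien-1-yl]-3-methylidene-4-(propan-2-ylidene)pyrrolidin-2-one (both C8 epimers of the side chain, i.e. C2)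
Conditions: (S)-BINOL (20 mol%), Ti(OiPr)4 (10 mol%), 4 Å MS, CH2Cl2, −20 °C; aq. NaHCO3
Reagents that add atoms: none
Why: In the Keck asymmetric allylation the (S)-BINOL–titanium catalyst should deliver the allyl group to the Si face of the enal, forming C5–C6 and setting (6S) under reagent control.

Step 17
Reactants: 24 homoallylic alcohol
Product: 25 (2E,4S)-8-[(tert-butyldimethylsilyl)oxy]-2-methyl-6-methylidene-1-[(2R)-4-methylidene-5-oxo-3-(propan-2-ylidene)pyrrolidin-2-yl]deca-2,9-dien-4-yl acetate
Conditions: Ac2O, pyridine, DMAP (cat.), CH2Cl2, 0 °C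
Reagents that add atoms: acetic anhydride, CC(=O)OC(C)=O
Why: DMAP-catalysed O-acetylation of the C6 alcohol proceeds with retention, and the lactam N–H is not acylated under these conditions.

Step 18
Reactants: 25 silyl ether acetate
Product: 26 (2E,4S)-8-hydroxy-2-methyl-6-methylidene-1-[(2R)-4-methylidene-5-oxo-3-(propan-2-ylidene)pyrrolidin-2-yl]deca-2,9-dien-4-yl acetate
Conditions: HF·pyridine, pyridine, THF, 0 °C → rt
Reagents that add atoms: none
Why: Buffered fluoride desilylation frees the C2 carbinol without acetate migration or ionisation of the allylic acetate.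

Step 19
Reactants: 26 C2 alcohol
Product: 27 (2E,4S)-2-methyl-6-methylidene-1-[(2R)-4-methylidene-5-oxo-3-(propan-2-ylidene)pyrrolidin-2-yl]-8-oxodeca-2,9-dien-4-yl acetate (vinyl ketone, cycloaddition precursor)
Conditions: Dess–Martin periodinane, NaHCO3, CH2Cl2, 0 °C; used at once
Reagents that add atoms: none
Why: Dess–Martin oxidation of the vinyl carbinol under buffered conditions gives the vinyl ketone while leaving the base- and acid-sensitive β,γ-placement of the C4 methylene untouched.

Step 20
Reactants: 27 vinyl ketone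
Product: 28 2-oxo-cespitulactam E [(1R,6S,7E,10R)-bicyclo[9.3.1] lactam with C2 ketone]
Conditions: PhMe (0.5 mM), BHT (0.2 equiv), silanised sealed vessel, 130–150 °C
Reagents that add atoms: none
Why: Heating brings the vinyl ketone over the s-cis-locked exocyclic diene in a concerted but asynchronous [4+2] cycloaddition in which the enone β-carbon C14 bonds ahead to the unsubstituted terminus C13 and C1 then closes on the dimethylated terminus C15; the closest known reaction type is the type 2 intramolecular Diels–Alder reaction of 2-tethered dienes with enones, which also tolerates an isopropylidene terminus when a gem-dimethyl bridge is made. The cyclohexene (C1, C14, C13, C12, C11, C15) closes by the cycloaddition itself, and the 12-membered ring (C1 to C11 plus C15) closes in the same event in the bridged 1,3-mode fixed by the attachment of the tether at C11, which leaves the new alkene at the bridgehead C11=C12 in conjugation with the lactam carbonyl. C1 is the only new stereocentre and is set by C10, because C9 leaves the flat lactam on one face and the compact transition state with the C2 carbonyl endo over C11 on that same face should give (1R) from (10R). The regiochemistry needed (C14 to C13, C1 to C15) is secured by the enone polarisation, by the larger diene HOMO coefficient at C13 and by the tether, and the face and endo selectivity by the short reach of the tether from C10. Chemoselectivity over oligomerisation, over [1,5]-hydrogen shift of the diene and over migration of the C4 methylene into conjugation is secured by high dilution, a radical inhibitor and neutral glass at moderate temperature. No Lewis acid is used, since an activated enone would be trapped by the C4 methylene in a six-ring cation–olefin closure and the lactam carbonyl would bind the acid first.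

Step 21
Reactants: 28 2-oxo-cespitulactam E
Product: 29 2-hydroxy-cespitulactam E (C2 configuration immaterial)
Conditions: NaBH4, CeCl3·7H2O, MeOH, −40 °C
Reagents that add atoms: none
Why: Luche reduction takes the isolated C2 ketone to the alcohol at low temperature without enolising C1 or C3, and leaves the acetate and the tetrasubstituted conjugated lactam alone.

Step 22
Reactants: 29 2-hydroxy-cespitulactam E
Product: 30 2-O-(phenoxythiocarbonyl)-2-hydroxy-cespitulactam E
Conditions: PhOC(S)Cl, pyridine, DMAP, CH2Cl2, rt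
Reagents that add atoms: O-phenyl chlorothionoformate, S=C(Cl)Oc1ccccc1
Why: Thionocarbonate formation under amine-base conditions activates the hindered C2 alcohol for radical cleavage without the strong base of a xanthate preparation, which would deprotonate the lactam N–H and endanger the acetate.

Step 23
Reactants: 30 thionocarbonate
Product: 31 cespitulactam E
Conditions: Bu3SnH (0.1 M), AIBN (cat.), PhMe, 90 °C
Reagents that add atoms: none
Why: Barton–McCombie deoxygenation generates the secondary C2 radical, which at this stannane concentration should be reduced faster than it can cyclise onto the C4 or C7 alkenes, leaving C1, C6 and C10 unchanged.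

**Compound list**

1 | (R)-2,2-dimethyl-1,3-dioxolane-4-carbaldehyde | CC1(C)OC[C@H](C=O)O1 | starting material
2 | 1-[(4R)-2,2-dimethyl-1,3-dioxolan-4-yl]-2-methylprop-2-en-1-ol (carbinol epimers) | C=C(C)C(O)[C@H]1COC(C)(C)O1 | intermediate
3 | 1-[(4R)-2,2-dimethyl-1,3-dioxolan-4-yl]-2-methylprop-2-en-1-one | C=C(C)C(=O)[C@H]1COC(C)(C)O1 | intermediate
4 | (1S)-1-[(4R)-2,2-dimethyl-1,3-dioxolan-4-yl]-2-methylprop-2-en-1-ol | C=C(C)[C@H](O)[C@H]1COC(C)(C)O1 | intermediate
5 | N-Boc-glycine | CC(C)(C)OC(=O)NCC(=O)O | starting material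
6 | (1S)-1-[(4R)-2,2-dimethyl-1,3-dioxolan-4-yl]-2-methylprop-2-en-1-yl N-Boc-glycinate | C=C(C)[C@H](OC(=O)CNC(=O)OC(C)(C)C)[C@H]1COC(C)(C)O1 | intermediate
7 | zinc-chelated ester enolate of 6 (N,O-chelate) | C=C(C)[C@H](OC1=CN(C(=O)OC(C)(C)C)[Zn]O1)[C@H]1COC(C)(C)O1 | intermediate
8 | (2R,4E)-2-(Boc-amino)-5-[(4S)-2,2-dimethyl-1,3-dioxolan-4-yl]-4-methylpent-4-enoic acid | CC(C)(C)OC(=O)N[C@H](C/C(C)=C/[C@H]1COC(C)(C)O1)C(=O)O | intermediate
9 | Weinreb amide of 8 | CC(C)(C)OC(=O)N[C@H](C/C(C)=C/[C@H]1COC(C)(C)O1)C(=O)N(C)OC | intermediate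
10 | tert-butyl N-[(4R,6E)-7-[(4S)-2,2-dimethyl-1,3-dioxolan-4-yl]-2,6-dimethyl-3-oxohept-6-en-4-yl]carbamate | CC(C)(C)OC(=O)N[C@H](C/C(C)=C/[C@H]1COC(C)(C)O1)C(=O)C(C)C | intermediate
11 | dipotassium N,O-dianion (C11=C15 enolate) of 10 | [K+].[K+].CC(C)(C)OC(=O)[N-][C@H](C/C(C)=C/[C@H]1COC(C)(C)O1)C([O-])=C(C)C | intermediate
12 | (4R,6E)-4-(Boc-amino)-7-[(4S)-2,2-dimethyl-1,3-dioxolan-4-yl]-2,6-dimethylhepta-2,6-dien-3-yl triflate | CC(C)(C)OC(=O)N[C@H](C/C(C)=C/[C@H]1COC(C)(C)O1)C(OS(=O)(=O)C(F)(F)F)=C(C)C | intermediate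
13 | methyl propiolate | C#CC(=O)OC | starting material
14 | methyl 2-(tributylstannyl)prop-2-enoate | C=C(C(=O)OC)[Sn](CCCC)(CCCC)CCCC | intermediate
15 | methyl (4R,6E)-4-(Boc-amino)-7-[(4S)-2,2-dimethyl-1,3-dioxolan-4-yl]-6-methyl-2-methylidene-3-(propan-2-ylidene)hept-6-enoate | CC(C)(C)OC(=O)N[C@H](C/C(C)=C/[C@H]1COC(C)(C)O1)C(=C(C)C)C(=C)C(=O)OC | intermediate
16 | methyl (4R,6E,8S)-4-amino-8,9-dihydroxy-6-methyl-2-methylidene-3-(propan-2-ylidene)non-6-enoate trifluoroacetate | N[C@H](C/C(C)=C/[C@H](O)CO)C(=C(C)C)C(=C)C(=O)OC.OC(=O)C(F)(F)F | intermediate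
17 | (5R)-5-[(2E,4S)-4,5-dihydroxy-2-methylpent-2-en-1-yl]-3-methylidene-4-(propan-2-ylidene)pyrrolidin-2-one | C=C1C(=O)N[C@H](C/C(C)=C/[C@H](O)CO)C1=C(C)C | intermediate
18 | (2E)-3-methyl-4-[(2R)-4-methylidene-5-oxo-3-(propan-2-ylidene)pyrrolidin-2-yl]but-2-enal | C=C1C(=O)N[C@H](C/C(C)=C/C=O)C1=C(C)C | intermediate
19 | acrolein | C=CC=O | starting material
20 | [2-(chloromethyl)prop-2-en-1-yl]trimethylsilane | C=C(CCl)C[Si](C)(C)C | starting material
21 | 5-(chloromethyl)hexa-1,5-dien-3-ol (racemic) | C=CC(O)CC(=C)CCl | intermediate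
22 | tert-butyl{[5-(chloromethyl)hexa-1,5-dien-3-yl]oxy}dimethylsilane | C=CC(O[Si](C)(C)C(C)(C)C)CC(=C)CCl | intermediate
23 | tributyl(2-{2-[(tert-butyldimethylsilyl)oxy]but-3-en-1-yl}prop-2-en-1-yl)stannane | C=CC(O[Si](C)(C)C(C)(C)C)CC(=C)C[Sn](CCCC)(CCCC)CCCC | intermediate
24 | (5R)-5-[(2E,4S)-8-(TBS-oxy)-4-hydroxy-2-methyl-6-methylidenedeca-2,9-dien-1-yl]-3-methylidene-4-(propan-2-ylidene)pyrrolidin-2-one (C2 epimers) | C=C1C(=O)N[C@H](C/C(C)=C/[C@@H](O)CC(=C)CC(O[Si](C)(C)C(C)(C)C)C=C)C1=C(C)C | intermediate
25 | C6 acetate of 24 | C=C1C(=O)N[C@H](C/C(C)=C/[C@@H](OC(C)=O)CC(=C)CC(O[Si](C)(C)C(C)(C)C)C=C)C1=C(C)C | intermediate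
26 | (2E,4S)-8-hydroxy-2-methyl-6-methylidene-1-[(2R)-4-methylidene-5-oxo-3-(propan-2-ylidene)pyrrolidin-2-yl]deca-2,9-dien-4-yl acetate (C2 epimers) | C=C1C(=O)N[C@H](C/C(C)=C/[C@@H](OC(C)=O)CC(=C)CC(O)C=C)C1=C(C)C | intermediate
27 | (2E,4S)-2-methyl-6-methylidene-1-[(2R)-4-methylidene-5-oxo-3-(propan-2-ylidene)pyrrolidin-2-yl]-8-oxodeca-2,9-dien-4-yl acetate | C=CC(=O)CC(=C)C[C@H](OC(C)=O)/C=C(\C)C[C@H]1NC(=O)C(=C)C1=C(C)C | intermediate
28 | 2-oxo-cespitulactam E | C=C1CC(=O)[C@@H]2CCC3=C([C@@H](C/C(C)=C/[C@@H](OC(C)=O)C1)NC3=O)C2(C)C | intermediate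
29 | 2-hydroxy-cespitulactam E (C2 unassigned) | C=C1CC(O)[C@@H]2CCC3=C([C@@H](C/C(C)=C/[C@@H](OC(C)=O)C1)NC3=O)C2(C)C | intermediate
30 | 2-O-(phenoxythiocarbonyl) derivative of 29 | C=C1CC(OC(=S)Oc4ccccc4)[C@@H]2CCC3=C([C@@H](C/C(C)=C/[C@@H](OC(C)=O)C1)NC3=O)C2(C)C | intermediate
31 | cespitulactam E | C=C1CC[C@@H]2CCC3=C([C@@H](C/C(C)=C/[C@@H](OC(C)=O)C1)NC3=O)C2(C)C | target

**Summary**

Total step count: 23. Longest linear sequence: 19 steps (steps 1–8, 10–12, 16–23).

**Steps most likely to fail**

Step 20. The bridging cycloaddition onto the hindered C15 terminus may be slower than intermolecular Diels–Alder oligomerisation, [1,5]-hydrogen shift of the diene, or drift of the C4 methylene into conjugation with the C2 ketone. The long tether may also fail to hold the endo approach on the C9 face, so that C1 forms without control. Fallback, setting out from enal 18 and chloro alcohol 21 and returning at 28: the six-membered ring is made first and the macrocycle closed afterwards at C5–C6. Alcohol 21 would be oxidised (Dess–Martin periodinane, NaHCO3) to 5-(chloromethyl)hexa-1,5-dien-3-one F1. Heating 18 with F1 in toluene should give, by intermolecular Diels–Alder reaction with the same regiochemistry, (2E)-4-{(1R,6R)-6-[3-(chloromethyl)but-3-enoyl]-7,7-dimethyl-3-oxo-2,3,4,5,6,7-hexahydro-1H-isoindol-1-yl}-3-methylbut-2-enal F2, which would have to be separated from its C1 epimer because no tether directs the face. Intramolecular Nozaki–Hiyama allylation (CrCl2, THF, high dilution) would then close the 12-membered ring to 6-O-deacetyl-2-oxo-cespitulactam E F3, separated from any C6 epimer. Acetylation (Ac2O, pyridine) returns to 28.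

Step 10. Transmetalation between the tetrasubstituted vinyl triflate and the 1-substituted vinylstannane may stall, so that protodestannylation and triflate hydrolysis take over. Fallback, setting out from triflate 12 and returning at lactam diol 17: the C11–C12 bond is made by ring-forming carbopalladation instead of cross-coupling. N-Acylation of 12 (LiHMDS, acryloyl chloride, THF, −78 °C) would give the N-acryloyl-N-Boc enol triflate F4. Intramolecular Heck reaction (Pd(OAc)2, PPh3, Et3N, MeCN, 70 °C), by 5-exo insertion at the acrylamide α-carbon and β-hydride elimination to the exocyclic methylene, would give tert-butyl (2R)-2-{(2E)-3-[(4S)-2,2-dimethyl-1,3-dioxolan-4-yl]-2-methylprop-2-en-1-yl}-4-methylidene-5-oxo-3-(propan-2-ylidene)pyrrolidine-1-carboxylate F5. TFA–H2O then removes the Boc group and the acetonide to give 17.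

Step 8. Deprotonation of the isopropyl methine may be slow, so that proton exchange erodes C10, enolisation turns toward C10, or the carbamate nitrogen is triflated. Fallback, setting out from Weinreb amide 9 and returning at triflate 12: the enolate is generated regiospecifically by conjugate reduction instead of deprotonation. Addition of isopropenylmagnesium bromide to 9 would give the isopropenyl ketone tert-butyl N-[(4R,6E)-7-[(4S)-2,2-dimethyl-1,3-dioxolan-4-yl]-2,6-dimethyl-3-oxohepta-1,6-dien-4-yl]carbamate F6. After N-deprotonation with one equivalent of LiHMDS, L-Selectride (THF, −78 °C) would reduce the enone 1,4, and the resulting C11=C15 enolate would be trapped with PhNTf2 to give 12.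

Further compounds
F1 | step 20 | 5-(chloromethyl)hexa-1,5-dien-3-one | C=CC(=O)CC(=C)CCl
F2 | step 20 | (2E)-4-{(1R,6R)-6-[3-(chloromethyl)but-3-enoyl]-7,7-dimethyl-3-oxo-2,3,4,5,6,7-hexahydro-1H-isoindol-1-yl}-3-methylbut-2-enal | O=C/C=C(\C)C[C@H]1NC(=O)C2=C1C(C)(C)[C@@H](CC2)C(=O)CC(=C)CCl
F3 | step 20 | 6-O-deacetyl-2-oxo-cespitulactam E | C=C1CC(=O)[C@@H]2CCC3=C([C@@H](C/C(C)=C/[C@@H](O)C1)NC3=O)C2(C)C
F4 | step 10 | (4R,6E)-4-[N-acryloyl-N-(tert-butoxycarbonyl)amino]-7-[(4S)-2,2-dimethyl-1,3-dioxolan-4-yl]-2,6-dimethylhepta-2,6-dien-3-yl triflate | CC(C)(C)OC(=O)N(C(=O)C=C)[C@H](C/C(C)=C/[C@H]1COC(C)(C)O1)C(OS(=O)(=O)C(F)(F)F)=C(C)C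
F5 | step 10 | tert-butyl (2R)-2-{(2E)-3-[(4S)-2,2-dimethyl-1,3-dioxolan-4-yl]-2-methylprop-2-en-1-yl}-4-methylidene-5-oxo-3-(propan-2-ylidene)pyrrolidine-1-carboxylate | C=C1C(=O)N(C(=O)OC(C)(C)C)[C@H](C/C(C)=C/[C@H]2COC(C)(C)O2)C1=C(C)C
F6 | step 8 | tert-butyl N-[(4R,6E)-7-[(4S)-2,2-dimethyl-1,3-dioxolan-4-yl]-2,6-dimethyl-3-oxohepta-1,6-dien-4-yl]carbamate | CC(C)(C)OC(=O)N[C@H](C/C(C)=C/[C@H]1COC(C)(C)O1)C(=O)C(C)=C
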